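## Retrosynthetic overview

1. Target ⇒ (desilylation, C7–O carbamoylation) silyl-protected 7-hydroxy macrolactam ⇒ open-chain primary (Z)-enamide carrying an aryl chloride, by cutting the aryl C–N bond. The 19-membered lactam is the only ring made and is closed by ring-closing N-arylation.
2. Seco-amide ⇒ C4–C15 diene + (Z)-3-iodoacrylamide (C3–C4, hydroboration/Suzuki); diene ⇒ (Z)-enal + (Z)-γ-methoxyallylborane (C6–C7, sets C6 and C7).
3. (Z)-Enal ⇒ C9 aldehyde (α-iodo Wittig fixes 8Z, formylation adds C7); C9 aldehyde ⇒ α-methoxy aldehyde + (Z)-crotylboronate (C10–C11, sets C10 and C11).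
4. α-Methoxy aldehyde ⇒ primary iodide + RAMP or SAMP hydrazone of methoxyacetaldehyde (C12–C13, sets C12); iodide ⇒ 3-bromo-5-chlorophenol + (S)-3-bromo-2-methylpropan-1-ol (aryl–C15, C14 from the chiral pool).
5. Ring order: the benzene ring is bought; the macrolactam is formed at step 15, followed only by carbamate formation and desilylation.

Assumption: the SMILES is taken literally, so both C2=C3 and C8=C9 are Z and the stereocentres are 6S,7S,10S,11R,12S,14R (geldanamycin-type locants, C1 = lactam carbonyl, C15 = benzylic CH2, are used only as atom labels).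

Abbreviation: Ar = 3-chloro-5-(triisopropylsilyloxy)phenyl.

## Route

Step 1
Reactants: 1 3-bromo-5-chlorophenol
Product: 2 (3-bromo-5-chlorophenoxy)triisopropylsilane
Conditions: i-Pr3SiCl, imidazole, DMF, 23 °C
Reagents that add atoms: triisopropylsilyl chloride, CC(C)[Si](Cl)(C(C)C)C(C)C
Why: Imidazole-promoted silylation of the phenol gives an aryl silyl ether that withstands the organometallic steps and is removed by fluoride at the end; no stereocentre is involved.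

Step 2
Reactants: 2 (3-bromo-5-chlorophenoxy)triisopropylsilane; 3 (S)-3-bromo-2-methylpropan-1-ol
Product: 5 (R)-3-[3-chloro-5-(triisopropylsilyloxy)phenyl]-2-methylpropan-1-ol, via aryl Grignard reagent 4 (not isolated)
Conditions: Mg, THF, 45 °C; then 3 (as its ClMg alkoxide, from MeMgCl), Fe(acac)3 (5 mol %), TMEDA, THF, 0 °C
Reagents that add atoms: none
Why: Magnesium inserts only into the C–Br bond and the iron-catalysed Kumada-type sp2–sp3 cross-coupling joins the aryl Grignard to the primary bromide, the C14 stereocentre from the chiral pool being untouched (its descriptor changes from S to R by priority only).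

Step 3
Reactants: 5 (R)-3-[3-chloro-5-(triisopropylsilyloxy)phenyl]-2-methylpropan-1-ol
Product: 6 (R)-[3-chloro-5-(3-iodo-2-methylpropyl)phenoxy]triisopropylsilane
Conditions: I2, PPh3, imidazole, CH2Cl2, 0 → 23 °C
Reagents that add atoms: iodine, [I][I]
Why: Appel-type iodination (Garegg–Samuelsson conditions) converts the primary alcohol into the iodide without touching the stereocentre or the aryl silyl ether.

Step 4
Reactants: 7 methoxyacetaldehyde; 8 1-amino-2-(methoxymethyl)pyrrolidine (RAMP or SAMP, whichever antipode gives S at C12 in step 5)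
Product: 9 (E)-N-(2-methoxyethylidene)-2-(methoxymethyl)pyrrolidin-1-amine
Conditions: CH2Cl2, MgSO4, 0 → 23 °C
Reagents that add atoms: none
Why: Hydrazone condensation of the aldehyde with the chiral hydrazine gives the E hydrazone, the auxiliary bringing its own stereocentre.

Step 5
Reactants: 9 (E)-N-(2-methoxyethylidene)-2-(methoxymethyl)pyrrolidin-1-amine; 6 (R)-[3-chloro-5-(3-iodo-2-methylpropyl)phenoxy]triisopropylsilane
Product: 11 N-[(1E,2S,4R)-5-Ar-2-methoxy-4-methylpentylidene]-2-(methoxymethyl)pyrrolidin-1-amine, via lithium azaenolate 10 (not isolated)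
Conditions: LiN(i-Pr)2, THF, 0 °C; then 6, −100 → 23 °C
Reagents that add atoms: none
Why: Enders hydrazone alkylation, in which the lithium-chelated E azaenolate is alkylated by the primary iodide on the face remote from the methoxymethyl arm, sets C12 as S under control of the chosen auxiliary enantiomer.

Step 6
Reactants: 11 N-[(1E,2S,4R)-5-Ar-2-methoxy-4-methylpentylidene]-2-(methoxymethyl)pyrrolidin-1-amine
Product: 12 (2S,4R)-5-Ar-2-methoxy-4-methylpentanal
Conditions: O3, CH2Cl2, −78 °C; N2 purge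
Reagents that add atoms: ozone, [O-][O+]=O
Why: Ozonolytic cleavage of the hydrazone C=N bond releases the α-methoxy aldehyde under neutral conditions at −78 °C, so C12 is not epimerised.

Step 7
Reactants: 12 (2S,4R)-5-Ar-2-methoxy-4-methylpentanal; 13 (Z)-crotylboronic acid pinacol ester
Product: 15 (3S,4R,5S,7R)-8-Ar-5-methoxy-3,7-dimethyloct-1-en-4-ol, via pinacol borate ester 14 (not isolated)
Conditions: toluene, 4 Å molecular sieves, −78 → 23 °C; then aq. NaHCO3
Reagents that add atoms: none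
Why: Hoffmann–Roush crotylboration through a closed chair transition state, where the Z crotyl geometry gives the 10,11-syn pair and the α-methoxy aldehyde reacts in the Cornforth (anti-dipole) arrangement, sets C10 (S) and C11 (R, 11,12-anti) under substrate control.

Step 8
Reactants: 15 (3S,4R,5S,7R)-8-Ar-5-methoxy-3,7-dimethyloct-1-en-4-ol
Product: 16 triethyl{[(3S,4R,5S,7R)-8-Ar-5-methoxy-3,7-dimethyloct-1-en-4-yl]oxy}silane
Conditions: Et3SiOTf, 2,6-lutidine, CH2Cl2, −78 °C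
Reagents that add atoms: triethylsilyl trifluoromethanesulfonate, CC[Si](CC)(CC)OS(=O)(=O)C(F)(F)F
Why: Silylation of the hindered secondary alcohol with the silyl triflate masks O11, so that O7 is the only free hydroxyl when the carbamate is installed.

Step 9
Reactants: 16 triethyl{[(3S,4R,5S,7R)-8-Ar-5-methoxy-3,7-dimethyloct-1-en-4-yl]oxy}silane
Product: 17 (2R,3R,4S,6R)-7-Ar-4-methoxy-2,6-dimethyl-3-(triethylsilyloxy)heptanal
Conditions: O3, pyridine, CH2Cl2, −78 °C
Reagents that add atoms: ozone, [O-][O+]=O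
Why: Ozonolysis of the monosubstituted alkene in the presence of pyridine gives the aldehyde directly, the chloroarene and silyl ethers being inert at −78 °C (C10 is unchanged in space; its descriptor becomes R by priority).

Step 10
Reactants: 17 (2R,3R,4S,6R)-7-Ar-4-methoxy-2,6-dimethyl-3-(triethylsilyloxy)heptanal
Product: 18 triethyl{[(2Z,4S,5R,6S,8R)-9-Ar-2-iodo-6-methoxy-4,8-dimethylnon-2-en-5-yl]oxy}silane
Conditions: [Ph3PEt]I, n-BuLi, THF, 23 °C; I2, −78 °C; NaN(SiMe3)2, −20 °C; then 17, −78 → −20 °C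
Reagents that add atoms: ethyltriphenylphosphonium iodide, CC[P+](c1ccccc1)(c1ccccc1)c1ccccc1.[I-]; iodine, [I][I]
Why: Stork–Zhao-type Wittig olefination with the α-iodo ylide is kinetically Z-selective, placing iodine cis to C10 and thereby fixing the 8Z geometry.

Step 11
Reactants: 18 triethyl{[(2Z,4S,5R,6S,8R)-9-Ar-2-iodo-6-methoxy-4,8-dimethylnon-2-en-5-yl]oxy}silane
Product: 20 (2Z,4S,5R,6S,8R)-9-Ar-6-methoxy-2,4,8-trimethyl-5-(triethylsilyloxy)non-2-enal, via alkenyllithium 19 (not isolated)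
Conditions: t-BuLi (2.1 equiv), Et2O, −78 °C; then DMF, −78 → 0 °C
Reagents that add atoms: N,N-dimethylformamide, CN(C)C=O
Why: Lithium–iodine exchange outruns any reaction of the aryl chloride and retains the alkene geometry, and formylation of the alkenyllithium with DMF gives the (Z)-enal carrying C7.

Step 12
Reactants: 20 (2Z,4S,5R,6S,8R)-9-Ar-6-methoxy-2,4,8-trimethyl-5-(triethylsilyloxy)non-2-enal; 21 allyl methyl ether
Product: 23 (3S,4S,5Z,7S,8R,9S,11R)-12-Ar-3,9-dimethoxy-5,7,11-trimethyl-8-(triethylsilyloxy)dodeca-1,5-dien-4-ol, via diisopinocampheylborinate 22 (not isolated)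
Conditions: 21, s-BuLi, THF, −78 °C; Ipc2BOMe [from (−)-α-pinene]; BF3·OEt2; then 20, −78 °C; NaBO3·4H2O, THF/H2O, 23 °C
Reagents that add atoms: none
Why: Brown alkoxyallylboration through a chair transition state, where the Z γ-methoxyallyl unit gives the 6,7-syn relationship and the isopinocampheyl groups derived from (−)-α-pinene direct attack on the Re face of the aldehyde, sets C7 (S) and C6 (S) under reagent control.

Step 13
Reactants: 24 propiolamide
Product: 25 (Z)-3-iodoprop-2-enamide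
Conditions: NaI, AcOH, 70 °C
Reagents that add atoms: sodium iodide, [Na+].[I-]
Why: Anti hydroiodination of the ynamide (conjugate addition of iodide, then protonation) gives the kinetic Z β-iodoacrylamide, as with propiolic acid and its esters.

Step 14
Reactants: 23 (3S,4S,5Z,7S,8R,9S,11R)-12-Ar-3,9-dimethoxy-5,7,11-trimethyl-8-(triethylsilyloxy)dodeca-1,5-dien-4-ol; 25 (Z)-3-iodoprop-2-enamide
Product: 27 (2Z,6S,7S,8Z,10S,11R,12S,14R)-15-Ar-7-hydroxy-6,12-dimethoxy-8,10,14-trimethyl-11-(triethylsilyloxy)pentadeca-2,8-dienamide, via B-alkyl-9-BBN borane 26 (not isolated)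
Conditions: 9-BBN, THF, 23 °C; then aq. K3PO4, 25, Pd(dppf)Cl2·CH2Cl2 (10 mol %), AsPh3, DMF, 23 °C
Reagents that add atoms: none
Why: 9-BBN hydroborates only the terminal alkene (anti-Markovnikov) and the B-alkyl Suzuki–Miyaura coupling with the vinyl iodide retains the Z geometry, the aryl chloride being inert under these conditions at 23 °C.

Step 15
Reactants: 27 (2Z,6S,7S,8Z,10S,11R,12S,14R)-15-Ar-7-hydroxy-6,12-dimethoxy-8,10,14-trimethyl-11-(triethylsilyloxy)pentadeca-2,8-dienamide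
Product: 28 (4Z,8S,9S,10Z,12S,13R,14S,16R)-9-hydroxy-8,14-dimethoxy-10,12,16-trimethyl-13-(triethylsilyloxy)-20-(triisopropylsilyloxy)-2-azabicyclo[16.3.1]docosa-1(21),4,10,18(22),19-pentaen-3-one
Conditions: Pd2(dba)3 (10 mol %), tBuBrettPhos (24 mol %), K3PO4, toluene/t-AmOH 9:1, 90 °C, 1 mM, slow addition of 27
Reagents that add atoms: none
Why: Proposed new method: ring-closing palladium-catalysed N-arylation of a primary (Z)-enamide by an unactivated aryl chloride, in which oxidative addition of the C–Cl bond to monoligated zerovalent palladium bearing tBuBrettPhos, phosphate-assisted binding of the amide as a κN-amidate on divalent palladium and C–N reductive elimination forced by the bulky biaryl phosphine close the 19-membered ring under high dilution, the Z olefin being preserved because the N–H is the only acidic site engaged, the tertiary alcohol co-solvent cannot deliver a palladium hydride and the β-alkyl acrylamide is a poor Heck acceptor; the closest known reaction types are the intermolecular Buchwald amidation of aryl chlorides by primary amides and the copper-mediated Goldberg macrolactam closure of aryl bromides used for benzenoid ansamycins, but closure of an aryl chloride onto a (Z)-acrylamide has not been shown.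

Step 16
Reactants: 28 (4Z,8S,9S,10Z,12S,13R,14S,16R)-9-hydroxy-8,14-dimethoxy-10,12,16-trimethyl-13-(triethylsilyloxy)-20-(triisopropylsilyloxy)-2-azabicyclo[16.3.1]docosa-1(21),4,10,18(22),19-pentaen-3-one
Product: 30 [(4Z,8S,9S,10Z,12S,13R,14S,16R)-8,14-dimethoxy-10,12,16-trimethyl-3-oxo-13-(triethylsilyloxy)-20-(triisopropylsilyloxy)-2-azabicyclo[16.3.1]docosa-1(21),4,10,18(22),19-pentaen-9-yl] carbamate, via N-trichloroacetyl carbamate 29 (not isolated)
Conditions: Cl3CC(O)NCO, CH2Cl2, 0 °C; then K2CO3, MeOH, 0 °C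
Reagents that add atoms: trichloroacetyl isocyanate, O=C=NC(=O)C(Cl)(Cl)Cl
Why: Kočovský carbamoylation, in which the only free hydroxyl (O7) adds to the acyl isocyanate and mild methanolysis removes the trichloroacetyl group, forms the carbamate C–O bond with C7 (S) retained; it is done after ring closure so that neither the carbamate N–H nor an allylic carbamate meets zerovalent palladium.

Step 17
Reactants: 30 [(4Z,8S,9S,10Z,12S,13R,14S,16R)-8,14-dimethoxy-10,12,16-trimethyl-3-oxo-13-(triethylsilyloxy)-20-(triisopropylsilyloxy)-2-azabicyclo[16.3.1]docosa-1(21),4,10,18(22),19-pentaen-9-yl] carbamate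
Product: 31 [(4Z,8S,9S,10Z,12S,13R,14S,16R)-13,20-dihydroxy-8,14-dimethoxy-10,12,16-trimethyl-3-oxo-2-azabicyclo[16.3.1]docosa-1(21),4,10,18(22),19-pentaen-9-yl] carbamate (CNP0263527.1)
Conditions: Bu4NF, AcOH, THF, 0 → 23 °C
Reagents that add atoms: none
Why: Buffered fluoride desilylation cleaves both the phenolic and the C11 silyl ether while leaving the carbamate, the lactam and both Z alkenes intact.

## Compound list

1 | 3-bromo-5-chlorophenol | Oc1cc(Cl)cc(Br)c1 | starting material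
2 | (3-bromo-5-chlorophenoxy)triisopropylsilane | CC(C)[Si](C(C)C)(C(C)C)Oc1cc(Cl)cc(Br)c1 | intermediate
3 | (S)-3-bromo-2-methylpropan-1-ol | BrC[C@@H](C)CO | starting material
4 | [3-chloro-5-(triisopropylsilyloxy)phenyl]magnesium bromide | CC(C)[Si](C(C)C)(C(C)C)Oc1cc(Cl)cc([Mg]Br)c1 | intermediate (not isolated)
5 | (R)-3-Ar-2-methylpropan-1-ol | CC(C)[Si](C(C)C)(C(C)C)Oc1cc(Cl)cc(C[C@@H](C)CO)c1 | intermediate
6 | (R)-[3-chloro-5-(3-iodo-2-methylpropyl)phenoxy]triisopropylsilane | CC(C)[Si](C(C)C)(C(C)C)Oc1cc(Cl)cc(C[C@@H](C)CI)c1 | intermediate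
7 | methoxyacetaldehyde | COCC=O | starting material
8 | 1-amino-2-(methoxymethyl)pyrrolidine (enantiopure RAMP or SAMP; auxiliary stereocentre left unspecified in the SMILES of 8–11) | COCC1CCCN1N | starting material
9 | (E)-N-(2-methoxyethylidene)-2-(methoxymethyl)pyrrolidin-1-amine | COC/C=N/N1CCCC1COC | intermediate
10 | lithium azaenolate of 9 (E C=C) | CO/C=C/N([Li])N1CCCC1COC | intermediate (not isolated)
11 | N-[(1E,2S,4R)-5-Ar-2-methoxy-4-methylpentylidene]-2-(methoxymethyl)pyrrolidin-1-amine | CC(C)[Si](C(C)C)(C(C)C)Oc1cc(Cl)cc(C[C@@H](C)C[C@H](OC)/C=N/N2CCCC2COC)c1 | intermediate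
12 | (2S,4R)-5-Ar-2-methoxy-4-methylpentanal | CC(C)[Si](C(C)C)(C(C)C)Oc1cc(Cl)cc(C[C@@H](C)C[C@H](OC)C=O)c1 | intermediate
13 | (Z)-crotylboronic acid pinacol ester | C/C=C\CB1OC(C)(C)C(C)(C)O1 | starting material
14 | pinacol borate ester of 15 (O-B(pin) at the 4-oxygen) | CC(C)[Si](C(C)C)(C(C)C)Oc1cc(Cl)cc(C[C@@H](C)C[C@H](OC)[C@H](OB2OC(C)(C)C(C)(C)O2)[C@@H](C)C=C)c1 | intermediate (not isolated)
15 | (3S,4R,5S,7R)-8-Ar-5-methoxy-3,7-dimethyloct-1-en-4-ol | CC(C)[Si](C(C)C)(C(C)C)Oc1cc(Cl)cc(C[C@@H](C)C[C@H](OC)[C@H](O)[C@@H](C)C=C)c1 | intermediate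
16 | triethyl{[(3S,4R,5S,7R)-8-Ar-5-methoxy-3,7-dimethyloct-1-en-4-yl]oxy}silane | CC(C)[Si](C(C)C)(C(C)C)Oc1cc(Cl)cc(C[C@@H](C)C[C@H](OC)[C@H](O[Si](CC)(CC)CC)[C@@H](C)C=C)c1 | intermediate
17 | (2R,3R,4S,6R)-7-Ar-4-methoxy-2,6-dimethyl-3-(triethylsilyloxy)heptanal | CC(C)[Si](C(C)C)(C(C)C)Oc1cc(Cl)cc(C[C@@H](C)C[C@H](OC)[C@H](O[Si](CC)(CC)CC)[C@@H](C)C=O)c1 | intermediate
18 | triethyl{[(2Z,4S,5R,6S,8R)-9-Ar-2-iodo-6-methoxy-4,8-dimethylnon-2-en-5-yl]oxy}silane | CC(C)[Si](C(C)C)(C(C)C)Oc1cc(Cl)cc(C[C@@H](C)C[C@H](OC)[C@H](O[Si](CC)(CC)CC)[C@@H](C)/C=C(C)\I)c1 | intermediate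
19 | (Z)-alkenyllithium from 18 (Li in place of I) | CC(C)[Si](C(C)C)(C(C)C)Oc1cc(Cl)cc(C[C@@H](C)C[C@H](OC)[C@H](O[Si](CC)(CC)CC)[C@@H](C)/C=C(C)\[Li])c1 | intermediate (not isolated)
20 | (2Z,4S,5R,6S,8R)-9-Ar-6-methoxy-2,4,8-trimethyl-5-(triethylsilyloxy)non-2-enal | CC(C)[Si](C(C)C)(C(C)C)Oc1cc(Cl)cc(C[C@@H](C)C[C@H](OC)[C@H](O[Si](CC)(CC)CC)[C@@H](C)/C=C(C)\C=O)c1 | intermediate
21 | allyl methyl ether (3-methoxyprop-1-ene) | COCC=C | starting material
22 | diisopinocampheylborinate of 23 (O-B(Ipc)2 at the 4-oxygen) | CC(C)[Si](C(C)C)(C(C)C)Oc1cc(Cl)cc(C[C@@H](C)C[C@H](OC)[C@H](O[Si](CC)(CC)CC)[C@@H](C)/C=C(C)\[C@H](OB([C@H]2C[C@H]3C[C@@H]([C@@H]2C)C3(C)C)[C@H]2C[C@H]3C[C@@H]([C@@H]2C)C3(C)C)[C@@H](OC)C=C)c1 | intermediate (not isolated)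
23 | (3S,4S,5Z,7S,8R,9S,11R)-12-Ar-3,9-dimethoxy-5,7,11-trimethyl-8-(triethylsilyloxy)dodeca-1,5-dien-4-ol | CC(C)[Si](C(C)C)(C(C)C)Oc1cc(Cl)cc(C[C@@H](C)C[C@H](OC)[C@H](O[Si](CC)(CC)CC)[C@@H](C)/C=C(C)\[C@H](O)[C@@H](OC)C=C)c1 | intermediate
24 | propiolamide (prop-2-ynamide) | C#CC(N)=O | starting material
25 | (Z)-3-iodoprop-2-enamide | NC(=O)/C=C\I | intermediate
26 | B-alkyl-9-BBN borane from 23 (9-BBN on the terminal carbon and on the 4-oxygen) | CC(C)[Si](C(C)C)(C(C)C)Oc1cc(Cl)cc(C[C@@H](C)C[C@H](OC)[C@H](O[Si](CC)(CC)CC)[C@@H](C)/C=C(C)\[C@H](OB2C3CCCC2CCC3)[C@@H](OC)CCB2C3CCCC2CCC3)c1 | intermediate (not isolated)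
27 | (2Z,6S,7S,8Z,10S,11R,12S,14R)-15-Ar-7-hydroxy-6,12-dimethoxy-8,10,14-trimethyl-11-(triethylsilyloxy)pentadeca-2,8-dienamide | CC(C)[Si](C(C)C)(C(C)C)Oc1cc(Cl)cc(C[C@@H](C)C[C@H](OC)[C@H](O[Si](CC)(CC)CC)[C@@H](C)/C=C(C)\[C@H](O)[C@@H](OC)CC/C=C\C(N)=O)c1 | intermediate
28 | (4Z,8S,9S,10Z,12S,13R,14S,16R)-9-hydroxy-8,14-dimethoxy-10,12,16-trimethyl-13-(triethylsilyloxy)-20-(triisopropylsilyloxy)-2-azabicyclo[16.3.1]docosa-1(21),4,10,18(22),19-pentaen-3-one | CC(C)[Si](C(C)C)(C(C)C)Oc1cc(C[C@@H](C)C[C@H](OC)[C@H](O[Si](CC)(CC)CC)[C@@H](C)/C=C(C)\[C@H](O)[C@@H](OC)CC/C=C\C(=O)N2)cc2c1 | intermediate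
29 | N-trichloroacetyl carbamate of 28 at O9 (O7 in geldanamycin locants) | CC(C)[Si](C(C)C)(C(C)C)Oc1cc(C[C@@H](C)C[C@H](OC)[C@H](O[Si](CC)(CC)CC)[C@@H](C)/C=C(C)\[C@H](OC(=O)NC(=O)C(Cl)(Cl)Cl)[C@@H](OC)CC/C=C\C(=O)N2)cc2c1 | intermediate (not isolated)
30 | [(4Z,8S,9S,10Z,12S,13R,14S,16R)-8,14-dimethoxy-10,12,16-trimethyl-3-oxo-13-(triethylsilyloxy)-20-(triisopropylsilyloxy)-2-azabicyclo[16.3.1]docosa-1(21),4,10,18(22),19-pentaen-9-yl] carbamate | CC(C)[Si](C(C)C)(C(C)C)Oc1cc(C[C@@H](C)C[C@H](OC)[C@H](O[Si](CC)(CC)CC)[C@@H](C)/C=C(C)\[C@H](OC(N)=O)[C@@H](OC)CC/C=C\C(=O)N2)cc2c1 | intermediate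
31 | [(4Z,8S,9S,10Z,12S,13R,14S,16R)-13,20-dihydroxy-8,14-dimethoxy-10,12,16-trimethyl-3-oxo-2-azabicyclo[16.3.1]docosa-1(21),4,10,18(22),19-pentaen-9-yl] carbamate (CNP0263527.1) | CO[C@H]1C[C@H](C)Cc2cc(O)cc(c2)NC(=O)/C=C\CC[C@H](OC)[C@@H](OC(N)=O)/C(C)=C\[C@H](C)[C@H]1O | target

## Step count and risks

Total step count: 17. Longest linear sequence: 15 (steps 1–3, 5–12, 14–17); steps 4 and 13 prepare the hydrazone and the iodoacrylamide.

Steps most likely to fail:

Step 5. The β-branched primary iodide is a slow electrophile, and the facial sense for an α-methoxy azaenolate is assumed to follow the usual Enders model. The fallback sets out from 6 and comes back at 12, and sets C12 by catalyst-controlled C–O bond formation instead. Copper-catalysed vinylation of 6 (vinylmagnesium bromide, CuI, THF) gives (S)-[3-chloro-5-(2-methylpent-4-en-1-yl)phenoxy]triisopropylsilane F1. Cross-metathesis with (Z)-but-2-ene-1,4-diyl dimethyl dicarbonate (second-generation Hoveyda–Grubbs catalyst) gives methyl [(2E,5S)-6-Ar-5-methylhex-2-en-1-yl] carbonate F2. Iridium-catalysed enantioselective allylic etherification with methanol ([Ir(cod)Cl]2, Feringa-type phosphoramidite, K3PO4) gives the branched ether {3-chloro-5-[(2R,4S)-4-methoxy-2-methylhex-5-en-1-yl]phenoxy}triisopropylsilane F3. Ozonolysis of F3 gives 12.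

Step 10. The α-iodo Wittig reaction typically gives moderate yields, and Z/E erosion or epimerisation at the α-carbon of 17 is possible. The fallback sets out from 17 and comes back at 20. Still–Gennari olefination (methyl 2-[bis(2,2,2-trifluoroethoxy)phosphoryl]propanoate, KN(SiMe3)2, 18-crown-6, THF, −78 °C) gives methyl (2Z,4S,5R,6S,8R)-9-Ar-6-methoxy-2,4,8-trimethyl-5-(triethylsilyloxy)non-2-enoate F4. Reduction with i-Bu2AlH gives (2Z,4S,5R,6S,8R)-9-Ar-6-methoxy-2,4,8-trimethyl-5-(triethylsilyloxy)non-2-en-1-ol F5. Oxidation with MnO2 gives 20.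

Step 15 (the proposed new ring closure). Possible failures are oligomerisation, Z to E isomerisation, Heck-type pathways, or loss of the phenolic silyl ether under hot base. The fallback uses known chemistry only, sets out from 23 and comes back at 28. Palladium-catalysed amination of the aryl chloride with ammonia (Pd[P(o-tol)3]2, Josiphos ligand CyPF-t-Bu, NH3 in 1,4-dioxane, NaOt-Bu) gives (3S,4S,5Z,7S,8R,9S,11R)-12-[3-amino-5-(triisopropylsilyloxy)phenyl]-3,9-dimethoxy-5,7,11-trimethyl-8-(triethylsilyloxy)dodeca-1,5-dien-4-ol F6. Hydroboration with 9-BBN gives its B-alkyl-9-BBN borane F7 (not isolated). Suzuki–Miyaura coupling with ethyl (Z)-3-iodoacrylate (Pd(dppf)Cl2·CH2Cl2, AsPh3, aq. K3PO4) gives ethyl (2Z,6S,7S,8Z,10S,11R,12S,14R)-15-[3-amino-5-(triisopropylsilyloxy)phenyl]-7-hydroxy-6,12-dimethoxy-8,10,14-trimethyl-11-(triethylsilyloxy)pentadeca-2,8-dienoate F8. Hydrolysis with Me3SnOH gives the corresponding amino acid (2Z,6S,7S,8Z,10S,11R,12S,14R)-15-[3-amino-5-(triisopropylsilyloxy)phenyl]-7-hydroxy-6,12-dimethoxy-8,10,14-trimethyl-11-(triethylsilyloxy)pentadeca-2,8-dienoic acid F9. Macrolactamisation (BOP-Cl, i-Pr2NEt, toluene, high dilution) gives 28.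

Further compounds
F1 | step 5 | (S)-[3-chloro-5-(2-methylpent-4-en-1-yl)phenoxy]triisopropylsilane | CC(C)[Si](C(C)C)(C(C)C)Oc1cc(Cl)cc(C[C@@H](C)CC=C)c1
F2 | step 5 | methyl [(2E,5S)-6-Ar-5-methylhex-2-en-1-yl] carbonate | CC(C)[Si](C(C)C)(C(C)C)Oc1cc(Cl)cc(C[C@@H](C)C/C=C/COC(=O)OC)c1
F3 | step 5 | {3-chloro-5-[(2R,4S)-4-methoxy-2-methylhex-5-en-1-yl]phenoxy}triisopropylsilane | CC(C)[Si](C(C)C)(C(C)C)Oc1cc(Cl)cc(C[C@@H](C)C[C@H](OC)C=C)c1
F4 | step 10 | methyl (2Z,4S,5R,6S,8R)-9-Ar-6-methoxy-2,4,8-trimethyl-5-(triethylsilyloxy)non-2-enoate | CC(C)[Si](C(C)C)(C(C)C)Oc1cc(Cl)cc(C[C@@H](C)C[C@H](OC)[C@H](O[Si](CC)(CC)CC)[C@@H](C)/C=C(C)\C(=O)OC)c1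
F5 | step 10 | (2Z,4S,5R,6S,8R)-9-Ar-6-methoxy-2,4,8-trimethyl-5-(triethylsilyloxy)non-2-en-1-ol | CC(C)[Si](C(C)C)(C(C)C)Oc1cc(Cl)cc(C[C@@H](C)C[C@H](OC)[C@H](O[Si](CC)(CC)CC)[C@@H](C)/C=C(C)\CO)c1
F6 | step 15 | (3S,4S,5Z,7S,8R,9S,11R)-12-[3-amino-5-(triisopropylsilyloxy)phenyl]-3,9-dimethoxy-5,7,11-trimethyl-8-(triethylsilyloxy)dodeca-1,5-dien-4-ol | CC(C)[Si](C(C)C)(C(C)C)Oc1cc(N)cc(C[C@@H](C)C[C@H](OC)[C@H](O[Si](CC)(CC)CC)[C@@H](C)/C=C(C)\[C@H](O)[C@@H](OC)C=C)c1
F7 | step 15 | B-alkyl-9-BBN borane from F6 (9-BBN on the terminal carbon and on the 4-oxygen) | CC(C)[Si](C(C)C)(C(C)C)Oc1cc(N)cc(C[C@@H](C)C[C@H](OC)[C@H](O[Si](CC)(CC)CC)[C@@H](C)/C=C(C)\[C@H](OB2C3CCCC2CCC3)[C@@H](OC)CCB2C3CCCC2CCC3)c1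
F8 | step 15 | ethyl (2Z,6S,7S,8Z,10S,11R,12S,14R)-15-[3-amino-5-(triisopropylsilyloxy)phenyl]-7-hydroxy-6,12-dimethoxy-8,10,14-trimethyl-11-(triethylsilyloxy)pentadeca-2,8-dienoate | CC(C)[Si](C(C)C)(C(C)C)Oc1cc(N)cc(C[C@@H](C)C[C@H](OC)[C@H](O[Si](CC)(CC)CC)[C@@H](C)/C=C(C)\[C@H](O)[C@@H](OC)CC/C=C\C(=O)OCC)c1
F9 | step 15 | (2Z,6S,7S,8Z,10S,11R,12S,14R)-15-[3-amino-5-(triisopropylsilyloxy)phenyl]-7-hydroxy-6,12-dimethoxy-8,10,14-trimethyl-11-(triethylsilyloxy)pentadeca-2,8-dienoic acid | CC(C)[Si](C(C)C)(C(C)C)Oc1cc(N)cc(C[C@@H](C)C[C@H](OC)[C@H](O[Si](CC)(CC)CC)[C@@H](C)/C=C(C)\[C@H](O)[C@@H](OC)CC/C=C\C(O)=O)c1
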